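**Retrosynthetic overview**

1. The target is a 2-methylhydroquinone whose ring carbon C6 carries a C20 chain (C1'–C16'; 2'E, 6'Z, 10'E; 5'-oxo; 13'R-hydroxy). It is traced back to quinone 24 (ring aromatised last by reduction), then to the C13' silyl ether 23 and the C5' alcohol 22, so the sensitive skipped enone is made late and on an oxidation-proof ring.
2. Key disconnection C1'–C2': one-flask methylalumination of terminal alkyne 15 and nickel-catalysed union of the resulting alkenylalane with chloromethylquinone 19. This forms C1'–C2', installs the C3' methyl and fixes the 2'E alkene.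
3. Enabling feature: C2'=C3' is an E-trisubstituted alkene with H on C2' and CH3 on C3', the retron of a syn Me–Al addition to a C2'≡C3' alkyne. C1' is a CH2 on ring carbon C2 of the six-membered carbocycle, which at the cyclohexa-2,5-diene-1,4-dione level makes the C1'–Cl bond a vinylogous α-chloroketone (benzylic-type) electrophile.
4. Alkyne 15: C4'–C5' by Barbier propargylation of (2Z,6E)-enal 12 (the C5' ketone is carried as a TES ether). C9'–C10' by B-alkyl Suzuki–Miyaura coupling of iodoalkene 7 with the 9-BBN adduct of (Z)-dienol 9. Iodoalkene 7 comes from catalytic asymmetric propargylation of 3-methylbut-2-enal (sets C13') and methylalumination/iodination (sets 10'E); the 6'Z alkene is bought with (Z)-enynol 8.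
5. Rings: the only ring, the six-membered carbocycle, is present from starting material 16. It is oxidised to the quinone in step 10, carried as the quinone through steps 11–15 and re-aromatised in step 16.

Key step: step 12

Assumption (chemistry): the (R)-configured phosphoric acid of step 1 is taken to deliver the propargyl group to the Re face of the enal carbonyl, as it does with aromatic and other α,β-unsaturated aldehydes; if the sense proved opposite, the (S)-acid would be used.

**Route**

Step 1
Reactants: 1 3-methylbut-2-enal; 2 allenylboronic acid pinacol ester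
Product: 4 (4R)-6-methylhept-5-en-1-yn-4-ol, via O-boronate ester 3 (not isolated)
Conditions: (R)-TRIP phosphoric acid (10 mol%), 4 Å MS, toluene, −20 °C; then aq. NaHCO3
Reagents that add atoms: none
Why: Chiral phosphoric acid-catalysed propargylboration through a closed six-membered SE2' transition state, in which the acid bridges a boronate oxygen and the formyl hydrogen, should deliver the propargyl group to the Re face and so set the (R)-carbinol (C13' of the target), while γ-attack of the allenyl unit gives the homopropargylic and not the allenic alcohol.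

Step 2
Reactants: 4 (4R)-6-methylhept-5-en-1-yn-4-ol
Product: 5 tert-butyldimethyl{[(4R)-6-methylhept-5-en-1-yn-4-yl]oxy}silane
Conditions: TBSCl, imidazole, DMF, rt
Reagents that add atoms: tert-butyldimethylsilyl chloride (TBSCl), CC(C)(C)[Si](C)(C)Cl
Why: Standard silylation of a secondary alcohol; the TBS ether should survive every operation up to step 15.

Step 3
Reactants: 5 tert-butyldimethyl{[(4R)-6-methylhept-5-en-1-yn-4-yl]oxy}silane
Product: 7 tert-butyl{[(1E,4R)-1-iodo-2,6-dimethylhepta-1,5-dien-4-yl]oxy}dimethylsilane, via alkenylalane 6 (not isolated)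
Conditions: AlMe3 (2.0 equiv), Cp2ZrCl2 (0.25 equiv), CH2Cl2, 0 °C → rt; then I2, THF, −30 → 0 °C
Reagents that add atoms: trimethylaluminium, C[Al](C)C; iodine, II
Why: Negishi zirconium-catalysed carboalumination adds Me–Al syn across the terminal alkyne with methyl on the internal carbon, and iodinolysis of the C–Al bond with retention gives the E-iodoalkene that becomes the C10'=C11' alkene.

Step 4
Reactants: 8 (2Z)-3-methylpent-2-en-4-yn-1-ol
Product: 9 (2Z)-3-methylpenta-2,4-dien-1-ol
Conditions: H2 (1 atm), Pd/CaCO3 poisoned with Pb(OAc)2 (Lindlar catalyst), quinoline, Et2O, 0 °C, stopped after 1 equiv H2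
Reagents that add atoms: none
Why: Semihydrogenation of a conjugated terminal alkyne over poisoned palladium should stop at the diene and leave the Z-trisubstituted alkene and its geometry untouched.

Step 5
Reactants: 9 (2Z)-3-methylpenta-2,4-dien-1-ol; 7 tert-butyl{[(1E,4R)-1-iodo-2,6-dimethylhepta-1,5-dien-4-yl]oxy}dimethylsilane
Product: 11 (2Z,6E,9R)-9-[(tert-butyldimethylsilyl)oxy]-3,7,11-trimethyldodeca-2,6,10-trien-1-ol, via bis-borane adduct 10 (not isolated)
Conditions: 9-BBN-H (2.2 equiv), THF, 0 °C → rt; then 7, Pd(dppf)Cl2 (5 mol%), AsPh3 (5 mol%), Cs2CO3 (3 equiv), DMF/H2O, rt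
Reagents that add atoms: none
Why: 9-BBN first caps the hydroxyl as a borinate and then hydroborates the monosubstituted diene terminus anti-Markovnikov (the trisubstituted alkene is too hindered), and the B-alkyl Suzuki–Miyaura coupling with the iodoalkene forms C9'–C10' with retention of both alkene geometries.

Step 6
Reactants: 11 (2Z,6E,9R)-9-[(tert-butyldimethylsilyl)oxy]-3,7,11-trimethyldodeca-2,6,10-trien-1-ol
Product: 12 (2Z,6E,9R)-9-[(tert-butyldimethylsilyl)oxy]-3,7,11-trimethyldodeca-2,6,10-trienal
Conditions: Dess–Martin periodinane (1.2 equiv), NaHCO3, CH2Cl2, 0 °C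
Reagents that add atoms: none
Why: Buffered Dess–Martin oxidation of the primary allylic alcohol should give the enal without acid or base strong enough to equilibrate the 2Z alkene.

Step 7
Reactants: 12 (2Z,6E,9R)-9-[(tert-butyldimethylsilyl)oxy]-3,7,11-trimethyldodeca-2,6,10-trienal; 13 3-bromoprop-1-yne
Product: 14 (5Z,9E,12R)-12-[(tert-butyldimethylsilyl)oxy]-6,10,14-trimethylpentadeca-5,9,13-trien-1-yn-4-ol (both C4 epimers)
Conditions: Zn dust, THF/sat. aq. NH4Cl, 0 °C → rt
Reagents that add atoms: none
Why: Barbier propargylation, in which allenylzinc bromide formed in the flask adds 1,2 to the enal through an SE2' transition state, should give the homopropargylic alcohol under near-neutral conditions that spare the Z-enal and the TBS ether; the new C4 centre is not controlled and need not be, since it becomes the C5' ketone.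

Step 8
Reactants: 14 (5Z,9E,12R)-12-[(tert-butyldimethylsilyl)oxy]-6,10,14-trimethylpentadeca-5,9,13-trien-1-yn-4-ol
Product: 15 (5Z,9E,12R)-12-[(tert-butyldimethylsilyl)oxy]-6,10,14-trimethyl-4-[(triethylsilyl)oxy]pentadeca-5,9,13-trien-1-yne
Conditions: TESCl, imidazole, CH2Cl2, 0 °C
Reagents that add atoms: chlorotriethylsilane (TESCl), CC[Si](CC)(CC)Cl
Why: Standard silylation; TES is chosen because it masks the C5' oxygen from AlMe3 and can later be removed in the presence of the TBS ether.

Step 9
Reactants: 16 2-hydroxy-3-methylbenzaldehyde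
Product: 17 2-(hydroxymethyl)-6-methylphenol
Conditions: NaBH4, MeOH, 0 °C
Reagents that add atoms: none
Why: Simple hydride reduction of the aromatic aldehyde to the benzylic alcohol.

Step 10
Reactants: 17 2-(hydroxymethyl)-6-methylphenol
Product: 18 2-(hydroxymethyl)-6-methylcyclohexa-2,5-diene-1,4-dione
Conditions: ON(SO3K)2 (Fremy's salt, 2.2 equiv), KH2PO4 buffer, H2O/acetone, 0 °C → rt
Reagents that add atoms: potassium nitrosodisulfonate, [K+].[K+].[O]N(S(=O)(=O)[O-])S(=O)(=O)[O-]
Why: Teuber oxidation, in which the phenoxyl radical is trapped at its free para carbon by a second nitroxide and loses imidodisulfonate, should give only the para-quinone because both ortho positions are substituted.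

Step 11
Reactants: 18 2-(hydroxymethyl)-6-methylcyclohexa-2,5-diene-1,4-dione
Product: 19 2-(chloromethyl)-6-methylcyclohexa-2,5-diene-1,4-dione
Conditions: 1-chloro-N,N,2-trimethylprop-1-en-1-amine (1.1 equiv), CH2Cl2, 0 °C; used at once
Reagents that add atoms: 1-chloro-N,N,2-trimethylprop-1-en-1-amine, CC(C)=C(Cl)N(C)C
Why: The α-chloroenamine activates the primary alcohol as an alkoxy-iminium species that collapses to the chloride and a neutral amide, so no free HCl, amine or phosphine that could add to the quinone is present.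

Step 12
Reactants: 15 (5Z,9E,12R)-12-[(tert-butyldimethylsilyl)oxy]-6,10,14-trimethyl-4-[(triethylsilyl)oxy]pentadeca-5,9,13-trien-1-yne; 19 2-(chloromethyl)-6-methylcyclohexa-2,5-diene-1,4-dione
Product: 21 2-[(2E,6Z,10E,13R)-13-[(tert-butyldimethylsilyl)oxy]-3,7,11,15-tetramethyl-5-[(triethylsilyl)oxy]hexadeca-2,6,10,14-tetraen-1-yl]-6-methylcyclohexa-2,5-diene-1,4-dione, via alkenylalane 20 (not isolated)
Conditions: AlMe3 (2.0 equiv), Cp2ZrCl2 (0.25 equiv), ClCH2CH2Cl, 0 °C → rt; volatiles and excess AlMe3 removed in vacuo; then 19 (0.9 equiv), NiCl2(PPh3)2 (5 mol%) pre-reduced with n-BuLi (10 mol%) to zerovalent nickel, THF, −20 → 0 °C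
Reagents that add atoms: trimethylaluminium, C[Al](C)C
Why: Zirconocene-catalysed syn-methylalumination of the terminal alkyne (Negishi carboalumination) puts CH3 on C3' and aluminium on C2' on the same side, so alkenylalane 20 carries the methyl branch and the 2'E geometry; zerovalent nickel then adds oxidatively to the C–Cl bond of 19, the alkenyl group passes from aluminium to nickel, and reductive elimination forms C1'–C2' with retention. The closest known reaction type is the nickel-catalysed coupling of alkenylalanes with chloromethylated para-quinones and with benzylic chlorides. No ring is closed and no stereocentre is formed; the one stereoelement created, the 2'E alkene, is controlled by the syn addition of Me–Al and the stereoretentive coupling, and the 13'R centre and the 6'Z and 10'E alkenes are only carried. The step needs regioselective methylalumination, secured by the terminal alkyne (the trisubstituted alkenes and silyl ethers of 15 do not react), and chemoselective reaction at the CH2Cl carbon instead of addition to the quinone C=O or C=C bonds, secured by the low nucleophilicity of the alkenylalane, by removal of excess AlMe3 before 19 is added, and by the fast nickel cycle at low temperature.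

Step 13
Reactants: 21 the TES/TBS-protected quinone
Product: 22 2-[(2E,6Z,10E,13R)-13-[(tert-butyldimethylsilyl)oxy]-5-hydroxy-3,7,11,15-tetramethylhexadeca-2,6,10,14-tetraen-1-yl]-6-methylcyclohexa-2,5-diene-1,4-dione
Conditions: PPTS (0.2 equiv), MeOH/CH2Cl2, 0 °C
Reagents that add atoms: none
Why: Acid-catalysed methanolysis should remove the TES ether much faster than the more hindered TBS ether, and the quinone is inert to these conditions.

Step 14
Reactants: 22 the C5' alcohol
Product: 23 2-[(2E,6Z,10E,13R)-13-[(tert-butyldimethylsilyl)oxy]-3,7,11,15-tetramethyl-5-oxohexadeca-2,6,10,14-tetraen-1-yl]-6-methylcyclohexa-2,5-diene-1,4-dione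
Conditions: Dess–Martin periodinane (1.5 equiv), NaHCO3, CH2Cl2, 0 °C → rt
Reagents that add atoms: none
Why: Dess–Martin oxidation under bicarbonate buffer gives the ketone at neutral pH, which should keep the C2'=C3' alkene out of conjugation and the 6'Z enone geometry intact, and the ring, already a quinone, cannot be over-oxidised.

Step 15
Reactants: 23 the C5' ketone
Product: 24 2-[(2E,6Z,10E,13R)-13-hydroxy-3,7,11,15-tetramethyl-5-oxohexadeca-2,6,10,14-tetraen-1-yl]-6-methylcyclohexa-2,5-diene-1,4-dione
Conditions: HF·pyridine, pyridine, THF, 0 °C → rt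
Reagents that add atoms: none
Why: Buffered fluoride cleavage of the secondary TBS ether is weakly acidic and should neither enolise the β,γ-unsaturated ketone nor ionise the allylic alcohol, so the C13' centre is untouched.

Step 16
Reactants: 24 the hydroxy keto quinone
Product: 25 2-[(2E,6Z,10E,13R)-13-hydroxy-3,7,11,15-tetramethyl-5-oxohexadeca-2,6,10,14-tetraen-1-yl]-6-methylbenzene-1,4-diol (target)
Conditions: Na2S2O4 (aq.), degassed Et2O, rt, under Ar
Reagents that add atoms: none
Why: Two-electron reduction of the quinone by dithionite restores the aromatic hydroquinone ring, while enones, isolated alkenes and the allylic alcohol are not reduced under these conditions.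

**Compound list**

1 | 3-methylbut-2-enal | CC(C)=CC=O | starting material
2 | 4,4,5,5-tetramethyl-2-(propa-1,2-dien-1-yl)-1,3,2-dioxaborolane (allenylboronic acid pinacol ester) | C=C=CB1OC(C)(C)C(C)(C)O1 | starting material
3 | 4,4,5,5-tetramethyl-2-{[(4R)-6-methylhept-5-en-1-yn-4-yl]oxy}-1,3,2-dioxaborolane (not isolated) | CC(C)=C[C@H](OB1OC(C)(C)C(C)(C)O1)CC#C | intermediate
4 | (4R)-6-methylhept-5-en-1-yn-4-ol | CC(C)=C[C@H](O)CC#C | intermediate
5 | tert-butyldimethyl{[(4R)-6-methylhept-5-en-1-yn-4-yl]oxy}silane | CC(C)=C[C@H](O[Si](C)(C)C(C)(C)C)CC#C | intermediate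
6 | {(1E,4R)-4-[(tert-butyldimethylsilyl)oxy]-2,6-dimethylhepta-1,5-dien-1-yl}dimethylalumane (not isolated) | CC(C)=C[C@H](O[Si](C)(C)C(C)(C)C)C/C(C)=C/[Al](C)C | intermediate
7 | tert-butyl{[(1E,4R)-1-iodo-2,6-dimethylhepta-1,5-dien-4-yl]oxy}dimethylsilane | CC(C)=C[C@H](O[Si](C)(C)C(C)(C)C)C/C(C)=C/I | intermediate
8 | (2Z)-3-methylpent-2-en-4-yn-1-ol | C#C/C(C)=C\CO | starting material
9 | (2Z)-3-methylpenta-2,4-dien-1-ol | C=C/C(C)=C\CO | intermediate
10 | 9-{[(2Z)-5-(9-borabicyclo[3.3.1]nonan-9-yl)-3-methylpent-2-en-1-yl]oxy}-9-borabicyclo[3.3.1]nonane (not isolated) | B1(C2CCCC1CCC2)CC/C(C)=C\COB1C2CCCC1CCC2 | intermediate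
11 | (2Z,6E,9R)-9-[(tert-butyldimethylsilyl)oxy]-3,7,11-trimethyldodeca-2,6,10-trien-1-ol | CC(C)=C[C@H](O[Si](C)(C)C(C)(C)C)C/C(C)=C/CC/C(C)=C\CO | intermediate
12 | (2Z,6E,9R)-9-[(tert-butyldimethylsilyl)oxy]-3,7,11-trimethyldodeca-2,6,10-trienal | CC(C)=C[C@H](O[Si](C)(C)C(C)(C)C)C/C(C)=C/CC/C(C)=C\C=O | intermediate
13 | 3-bromoprop-1-yne (propargyl bromide) | C#CCBr | starting material
14 | (5Z,9E,12R)-12-[(tert-butyldimethylsilyl)oxy]-6,10,14-trimethylpentadeca-5,9,13-trien-1-yn-4-ol (both C4 epimers) | CC(C)=C[C@H](O[Si](C)(C)C(C)(C)C)C/C(C)=C/CC/C(C)=C\C(O)CC#C | intermediate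
15 | (5Z,9E,12R)-12-[(tert-butyldimethylsilyl)oxy]-6,10,14-trimethyl-4-[(triethylsilyl)oxy]pentadeca-5,9,13-trien-1-yne (both C4 epimers) | CC(C)=C[C@H](O[Si](C)(C)C(C)(C)C)C/C(C)=C/CC/C(C)=C\C(O[Si](CC)(CC)CC)CC#C | intermediate
16 | 2-hydroxy-3-methylbenzaldehyde | Cc1cccc(C=O)c1O | starting material
17 | 2-(hydroxymethyl)-6-methylphenol | Cc1cccc(CO)c1O | intermediate
18 | 2-(hydroxymethyl)-6-methylcyclohexa-2,5-diene-1,4-dione | CC1=CC(=O)C=C(CO)C1=O | intermediate
19 | 2-(chloromethyl)-6-methylcyclohexa-2,5-diene-1,4-dione | CC1=CC(=O)C=C(CCl)C1=O | intermediate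
20 | {(1E,5Z,9E,12R)-12-[(tert-butyldimethylsilyl)oxy]-2,6,10,14-tetramethyl-4-[(triethylsilyl)oxy]pentadeca-1,5,9,13-tetraen-1-yl}dimethylalumane (not isolated) | CC(C)=C[C@H](O[Si](C)(C)C(C)(C)C)C/C(C)=C/CC/C(C)=C\C(O[Si](CC)(CC)CC)C/C(C)=C/[Al](C)C | intermediate
21 | 2-[(2E,6Z,10E,13R)-13-[(tert-butyldimethylsilyl)oxy]-3,7,11,15-tetramethyl-5-[(triethylsilyl)oxy]hexadeca-2,6,10,14-tetraen-1-yl]-6-methylcyclohexa-2,5-diene-1,4-dione | CC(C)=C[C@H](O[Si](C)(C)C(C)(C)C)C/C(C)=C/CC/C(C)=C\C(O[Si](CC)(CC)CC)C/C(C)=C/CC1=CC(=O)C=C(C)C1=O | intermediate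
22 | 2-[(2E,6Z,10E,13R)-13-[(tert-butyldimethylsilyl)oxy]-5-hydroxy-3,7,11,15-tetramethylhexadeca-2,6,10,14-tetraen-1-yl]-6-methylcyclohexa-2,5-diene-1,4-dione | CC(C)=C[C@H](O[Si](C)(C)C(C)(C)C)C/C(C)=C/CC/C(C)=C\C(O)C/C(C)=C/CC1=CC(=O)C=C(C)C1=O | intermediate
23 | 2-[(2E,6Z,10E,13R)-13-[(tert-butyldimethylsilyl)oxy]-3,7,11,15-tetramethyl-5-oxohexadeca-2,6,10,14-tetraen-1-yl]-6-methylcyclohexa-2,5-diene-1,4-dione | CC(C)=C[C@H](O[Si](C)(C)C(C)(C)C)C/C(C)=C/CC/C(C)=C\C(=O)C/C(C)=C/CC1=CC(=O)C=C(C)C1=O | intermediate
24 | 2-[(2E,6Z,10E,13R)-13-hydroxy-3,7,11,15-tetramethyl-5-oxohexadeca-2,6,10,14-tetraen-1-yl]-6-methylcyclohexa-2,5-diene-1,4-dione | CC(C)=C[C@H](O)C/C(C)=C/CC/C(C)=C\C(=O)C/C(C)=C/CC1=CC(=O)C=C(C)C1=O | intermediate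
25 | 2-[(2E,6Z,10E,13R)-13-hydroxy-3,7,11,15-tetramethyl-5-oxohexadeca-2,6,10,14-tetraen-1-yl]-6-methylbenzene-1,4-diol | CC(C)=C[C@H](O)C/C(C)=C/CC/C(C)=C\C(=O)C/C(C)=C/Cc1cc(O)cc(C)c1O | target

**Step count and risks**

Total step count: 16. Longest linear sequence: 12 steps (steps 1, 2, 3, 5, 6, 7, 8, 12, 13, 14, 15, 16).

Steps most likely to fail:

Step 12. The quinone 19 has two unsubstituted ring positions. Addition of aluminium-bound groups to its C=C or C=O bonds, or reduction of the quinone by the low-valent nickel, may outrun the cross-coupling. The fallback moves the union to a neutral organotin reagent and palladium catalysis. It sets out from 15 through the alkenylalane 20, which is quenched with I2 to give the (1E)-iodoalkene F1. Iodine–lithium exchange (t-BuLi, Et2O, −78 °C) gives the alkenyllithium F2, which is trapped with Bu3SnCl to give the alkenylstannane F3. Stille coupling of F3 with 19 (Pd2(dba)3, AsPh3, THF, rt to 45 °C) forms the same C1'–C2' bond with retention and comes back to the route at compound 21.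

Step 11. Addition of chloride or adventitious HCl to the electron-poor quinone, or decomposition of the quinonylmethyl chloride while it forms, may erode the material. The fallback installs the chloride at the arene oxidation level and unveils the quinone afterwards. It sets out from 18: reduction with Na2S2O4 gives the hydroquinone F4; Me2SO4/K2CO3 in acetone methylates both phenols to give the dimethyl ether F5; SOCl2 in CH2Cl2 at 0 °C gives the benzylic chloride F6. Oxidative demethylation of F6 with (NH4)2Ce(NO3)6 in MeCN/H2O at 0 °C comes back to the route at compound 19.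

Step 1. Facial discrimination by the chiral acid may be insufficient (or of the wrong sense) for this small β,β-disubstituted enal. The fallback replaces catalyst control by a kinetic resolution. It sets out from 1 and 13: Barbier propargylation (Zn, THF/aq. NH4Cl) gives the racemic alcohol F7. Sharpless kinetic resolution (Ti(OiPr)4, L-(+)-diisopropyl tartrate, t-BuOOH, 4 Å MS, CH2Cl2, −20 °C, run somewhat beyond half conversion) should epoxidise the (S)-enantiomer to the epoxy alcohol F8, which is removed by chromatography, and leave the (R)-alcohol, so that the fallback comes back to the route at compound 4.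

Further compounds
F1 | step 12 | tert-butyl{[(3R,5E,9Z,13E)-14-iodo-2,6,10,13-tetramethyl-11-[(triethylsilyl)oxy]tetradeca-2,5,9,13-tetraen-4-yl]oxy}dimethylsilane (E-iodoalkene from 20) | CC(C)=C[C@H](O[Si](C)(C)C(C)(C)C)C/C(C)=C/CC/C(C)=C\C(O[Si](CC)(CC)CC)C/C(C)=C/I
F2 | step 12 | alkenyllithium from F1 (not isolated) | CC(C)=C[C@H](O[Si](C)(C)C(C)(C)C)C/C(C)=C/CC/C(C)=C\C(O[Si](CC)(CC)CC)C/C(C)=C/[Li]
F3 | step 12 | tributyl{(1E,5Z,9E,12R)-12-[(tert-butyldimethylsilyl)oxy]-2,6,10,14-tetramethyl-4-[(triethylsilyl)oxy]pentadeca-1,5,9,13-tetraen-1-yl}stannane | CC(C)=C[C@H](O[Si](C)(C)C(C)(C)C)C/C(C)=C/CC/C(C)=C\C(O[Si](CC)(CC)CC)C/C(C)=C/[Sn](CCCC)(CCCC)CCCC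
F4 | step 11 | 2-(hydroxymethyl)-6-methylbenzene-1,4-diol | Cc1cc(O)cc(CO)c1O
F5 | step 11 | (2,5-dimethoxy-3-methylphenyl)methanol | COc1cc(C)c(OC)c(CO)c1
F6 | step 11 | 1-(chloromethyl)-2,5-dimethoxy-3-methylbenzene | COc1cc(C)c(OC)c(CCl)c1
F7 | step 1 | racemic 6-methylhept-5-en-1-yn-4-ol | CC(C)=CC(O)CC#C
F8 | step 1 | (1S)-1-[(2S)-3,3-dimethyloxiran-2-yl]but-3-yn-1-ol | C#CC[C@H](O)[C@@H]1OC1(C)C
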